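**Retrosynthetic overview**
1. The target comes from its methyl ester (saponification), which comes from a ring-D lactol by Wittig isopropylidenation of a masked aldehyde.
2. Key disconnection C6–C1'': the lactol is made from an aromatic 6-prenyl-5,7-dihydroxychromanone ester and an α-methylene aldehyde by a biomimetic alkylative dearomatisation, the laboratory copy of the presumed biosynthetic C6 alkylation of a prenylated acylphloroglucinol, under chiral ammonium ion-pair control.
3. Enabling feature: C6 of ring A lies between the oxygen-bearing C5 and C7 (a latent 1,3-dicarbonyl α-carbon), and C2'', which is 1,3 to C6, carries an isobutenyl group that is a formyl group in disguise. O5–C5–C6–C1''–C2''–C3'' can therefore close to a temporary six-membered lactol (ring D) in which the C6 configuration dictates that of C2''.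
4. The aromatic ester is built on 5,7-dihydroxycoumarin, where one 7-O-methyl group makes each later ring-A event regiospecific (C1' by rhodium-catalysed 1,4-addition, ortho-acylation, ring B closure on the only free phenol, prenylation of the only free carbon). The aldehyde comes from ethyl 2-(bromomethyl)acrylate.
5. Ring order: ring A and lactone ring C come with the coumarin; ring B closes in step 7; ring C is opened in step 9; ring D closes in step 10 and is opened in step 11.

Key step: step 10

Assumptions (chemistry): ring A/B atoms carry chromanone numbers (O1, C2, C3, C4, C4a, C5–C8, C8a); C1' is the benzylic carbon; C1'' is the CH2 on C6, C2'' the adjacent CH, C3'' the formyl carbon that becomes the CH= of the isobutenyl group. The target is treated as one of several fast-equilibrating β-triketone tautomers. The sense of induction of the chiral catalysts in steps 5 and 7 is assigned by analogy with close substrates; the antipodal ligand or pseudo-enantiomeric alkaloid is the direct remedy if a sense proves opposite. Step 10 is written for the ammonium salt that gives 14.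

**Route**

Step 1
Reactants: 1 ethyl 2-(bromomethyl)prop-2-enoate
Product: 2 ethyl 5-methyl-2-methylidenehex-5-enoate
Conditions: 2-methylallylMgCl (1.1 equiv), CuI (10 mol%), THF, −78 → −30 °C
Reagents that add atoms: 2-methylallylmagnesium chloride, C=C(C)C[Mg]Cl
Why: Copper-catalysed allylic substitution of the allylic bromide by the Grignard reagent (SN2 and SN2' attack give the same product because both allyl units are symmetric) should be faster at low temperature than addition to the ester; no stereocentre is formed.

Step 2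
Reactants: 2 ethyl 5-methyl-2-methylidenehex-5-enoate
Product: 3 5-methyl-2-methylidenehex-5-en-1-ol
Conditions: i-Bu2AlH (2.3 equiv), CH2Cl2, −78 → 0 °C; aq. KNaC4H4O6 (potassium sodium tartrate)
Reagents that add atoms: none
Why: i-Bu2AlH reduces the conjugated ester by 1,2-hydride delivery to the allylic alcohol without touching either alkene; no stereocentre is formed.

Step 3
Reactants: 3 5-methyl-2-methylidenehex-5-en-1-ol
Product: 4 5-methyl-2-methylidenehex-5-enal
Conditions: MnO2 (activated, 15 equiv), CH2Cl2, 23 °C; used at once as a cold solution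
Reagents that add atoms: none
Why: MnO2 allylic oxidation acts only on the allylic alcohol and stops at the aldehyde, giving the α-methylene aldehyde that is used directly because it polymerises on storage; no stereocentre is formed.

Step 4
Reactants: 5 5,7-dihydroxy-2H-chromen-2-one
Product: 6 5-hydroxy-7-methoxy-2H-chromen-2-one
Conditions: MeI (1.05 equiv), K2CO3 (1.1 equiv), acetone, 23 °C
Reagents that add atoms: iodomethane, CI
Why: Williamson etherification with one equivalent of MeI should take place at 7-OH, the more acidic and less hindered phenol (para-conjugated to the pyranone carbonyl), and leave 5-OH free; no stereocentre is formed.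

Step 5
Reactants: 6 5-hydroxy-7-methoxy-2H-chromen-2-one
Product: 7 (4R)-5-hydroxy-7-methoxy-4-phenyl-3,4-dihydro-2H-chromen-2-one
Conditions: PhB(OH)2 (5 equiv), Rh(acac)(C2H4)2 (3 mol%), (R)-5,5'-bis(diphenylphosphino)-4,4'-bi-1,3-benzodioxole [(R)-SEGPHOS] (3.3 mol%), 1,4-dioxane/H2O 10:1, 60 °C
Reagents that add atoms: phenylboronic acid, OB(O)c1ccccc1
Why: Hayashi–Miyaura rhodium-catalysed asymmetric 1,4-addition of an arylboronic acid to a coumarin, a documented acceptor class; the chiral diphosphine selects the face of C4 in the aryl-rhodium insertion and so sets the (R) benzylic centre (C1' of the target).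

Step 6
Reactants: 7 (4R)-5-hydroxy-7-methoxy-4-phenyl-3,4-dihydro-2H-chromen-2-one
Product: 8 (4R)-5-hydroxy-7-methoxy-6-[(2E)-2-methylbut-2-enoyl]-4-phenyl-3,4-dihydro-2H-chromen-2-one
Conditions: tigloyl chloride (1.3 equiv), TiCl4 (2.5 equiv), ClCH2CH2Cl, 0 → 40 °C
Reagents that add atoms: (2E)-2-methylbut-2-enoyl chloride (tigloyl chloride), C/C=C(\C)C(Cl)=O
Why: Friedel–Crafts acylation directed by the titanium phenoxide should deliver the acyl group to the only free position ortho to 5-OH (coumarin C6, the future C4a), the product being held as an unreactive titanium chelate; no stereocentre is formed.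

Step 7
Reactants: 8 (4R)-5-hydroxy-7-methoxy-6-[(2E)-2-methylbut-2-enoyl]-4-phenyl-3,4-dihydro-2H-chromen-2-one
Product: 9 δ-lactone (onto O7) of (3R)-3-[(2R,3S)-7-hydroxy-5-methoxy-2,3-dimethyl-4-oxo-3,4-dihydro-2H-chromen-8-yl]-3-phenylpropanoic acid
Conditions: (−)-quinine (20 mol%), PhCl, 23 °C
Reagents that add atoms: none
Why: Cinchona-alkaloid-catalysed intramolecular oxa-Michael addition (6-endo-trig) of the only free phenol to the tigloyl enone, known for o-hydroxyaryl tigloyl ketones on coumarins; the alkaloid selects the face of the β-carbon and should set C2 as (R), while kinetic protonation gives mainly the cis C3 epimer, which is corrected in step 8.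

Step 8
Reactants: 9 δ-lactone (onto O7) of (3R)-3-[(2R,3S)-7-hydroxy-5-methoxy-2,3-dimethyl-4-oxo-3,4-dihydro-2H-chromen-8-yl]-3-phenylpropanoic acid
Product: 10 δ-lactone (onto O7) of (3R)-3-[(2R,3R)-5,7-dihydroxy-2,3-dimethyl-4-oxo-3,4-dihydro-2H-chromen-8-yl]-3-phenylpropanoic acid
Conditions: MgI2·OEt2 (4 equiv), toluene/THF, 70 °C; aq. NH4Cl
Reagents that add atoms: none
Why: MgI2 chelated between the C4 carbonyl and the peri methoxy oxygen cleaves only that methyl ether (iodide SN2 at the methyl group) and, through the magnesium enolate, should equilibrate C3 to the more stable trans (2R,3R) isomer with both methyl groups pseudo-equatorial, C2 being untouched.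

Step 9
Reactants: 10 δ-lactone (onto O7) of (3R)-3-[(2R,3R)-5,7-dihydroxy-2,3-dimethyl-4-oxo-3,4-dihydro-2H-chromen-8-yl]-3-phenylpropanoic acid
Product: 12 methyl (3R)-3-[(2R,3R)-5,7-dihydroxy-2,3-dimethyl-6-(3-methylbut-2-en-1-yl)-4-oxo-3,4-dihydro-2H-chromen-8-yl]-3-phenylpropanoate, via ring-opened methyl ester 11 (not isolated)
Conditions: NaOMe (4 equiv), MeOH, 0 → 23 °C; then prenyl bromide (1.1 equiv), 0 °C; pH 7 buffer
Reagents that add atoms: sodium methoxide (in methanol), C[O-].[Na+]; 1-bromo-3-methylbut-2-ene (prenyl bromide), CC(C)=CCBr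
Why: Methoxide opens the aryl ester (acyl substitution with the 7-phenoxide as leaving group) and the resulting phloroglucinol-type dianion should undergo C-alkylation with prenyl bromide in the protic solvent at C6, the only unsubstituted ring carbon, flanked by O5 and O7; no stereocentre is formed and C3 stays in its trans thermodynamic configuration.

Step 10
Reactants: 12 methyl (3R)-3-[(2R,3R)-5,7-dihydroxy-2,3-dimethyl-6-(3-methylbut-2-en-1-yl)-4-oxo-3,4-dihydro-2H-chromen-8-yl]-3-phenylpropanoate; 4 5-methyl-2-methylidenehex-5-enal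
Product: 14 ring-D lactol of the C6 adduct (6S,2''R; anomer mixture at C3''), via open-chain aldehyde adduct 13 (not isolated)
Conditions: N-(9-anthracenylmethyl)-O-allylcinchoninium or -cinchonidinium bromide (20 mol%, the pseudo-enantiomer that delivers the 6S lactol), CsOH·H2O (3 equiv), 4 (2 equiv), CH2Cl2/toluene 1:1, −50 °C; then AcOH (4 equiv), pyrrolidine (20 mol%), THF, 23 °C
Reagents that add atoms: none
Why: The caesium phenoxide of 12, paired with the chiral ammonium cation, adds through C6 (ortho to O5 and O7, para to O1) to the CH2 terminus of enal 4 in a dearomative conjugate addition, the aldehyde enolate is protonated, and after neutralisation the C5 enol oxygen adds to the formyl group to close ring D as a lactol (6-exo-trig hemiacetalisation). The closest known reaction types are the chiral-ammonium phase-transfer alkylative dearomatisation of prenylated acylphloroglucinols with enals and the Michael addition/hemiacetalisation of cyclic 1,3-diones with enals. C6 is set by the ion pair, which exposes one face of the planar phenoxide to the enal (catalyst control, since the existing centres are remote). C2'' is set under thermodynamic control: pyrrolidine epimerises the formyl-bearing carbon through the enamine of the open form, and in ring D the prenyl group on C6 is forced axial by the near-planar ring A, so that only the epimer with the C2'' side chain equatorial, which corresponds to the (6S,2''R) relationship of the target, avoids a 1,3-diaxial clash. The step needs C- over O-attack (oxa-Michael addition is reversible and the C-adduct is the sink), C6 over C8 (C8 already carries the branched benzylic substituent) and 1,4- over 1,2-addition (soft delocalised nucleophile); the anomeric carbon is left as a mixture because it becomes sp2 in step 11.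

Step 11
Reactants: 14 ring-D lactol of the C6 adduct (6S,2''R; anomer mixture at C3'')
Product: 16 methyl (3R)-3-{(2R,3R,6S)-4-hydroxy-2,3-dimethyl-6-(3-methylbut-2-en-1-yl)-6-[(2R)-5-methyl-2-(2-methylprop-1-en-1-yl)hex-5-en-1-yl]-5,7-dioxo-2,3,6,7-tetrahydro-5H-chromen-8-yl}-3-phenylpropanoate, via open-chain (2''R)-aldehyde 15 (not isolated)
Conditions: i-PrPPh3I (4 equiv), n-BuLi (3.9 equiv), THF, 0 °C; 14 added at −78 °C, then → 0 °C; pH 5 phosphate buffer
Reagents that add atoms: isopropyltriphenylphosphonium iodide, CC(C)[P+](c1ccccc1)(c1ccccc1)c1ccccc1.[I-]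
Why: Wittig olefination of a lactol through its open hydroxy-aldehyde form with a non-stabilised ylide (the first equivalent of ylide deprotonates and opens ring D to the aldehyde and an unreactive triketonate) builds the C3''=C(CH3)2 bond; addition to the aldehyde should be faster than α-deprotonation, so C2'' keeps its configuration, and no E/Z issue arises.

Step 12
Reactants: 16 methyl (3R)-3-{(2R,3R,6S)-4-hydroxy-2,3-dimethyl-6-(3-methylbut-2-en-1-yl)-6-[(2R)-5-methyl-2-(2-methylprop-1-en-1-yl)hex-5-en-1-yl]-5,7-dioxo-2,3,6,7-tetrahydro-5H-chromen-8-yl}-3-phenylpropanoate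
Product: 17 (3R)-3-{(2R,3R,6S)-4-hydroxy-2,3-dimethyl-6-(3-methylbut-2-en-1-yl)-6-[(2R)-5-methyl-2-(2-methylprop-1-en-1-yl)hex-5-en-1-yl]-5,7-dioxo-2,3,6,7-tetrahydro-5H-chromen-8-yl}-3-phenylpropanoic acid
Conditions: LiOH·H2O (4 equiv), THF/H2O 3:1, 0 → 23 °C; 1 M HCl to pH 4 at 0 °C
Reagents that add atoms: lithium hydroxide monohydrate, [Li+].[OH-].O
Why: Saponification of the methyl ester with LiOH, during which ring A is protected as its delocalised enolate; cold acidification to pH 4 should return the enol form without acid-induced cyclisation of the prenyl groups, and no stereocentre is touched.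

**Compound list**
1 | ethyl 2-(bromomethyl)prop-2-enoate | C=C(CBr)C(=O)OCC | starting material
2 | ethyl 5-methyl-2-methylidenehex-5-enoate | C=C(C)CCC(=C)C(=O)OCC | intermediate
3 | 5-methyl-2-methylidenehex-5-en-1-ol | C=C(C)CCC(=C)CO | intermediate
4 | 5-methyl-2-methylidenehex-5-enal | C=C(C)CCC(=C)C=O | intermediate
5 | 5,7-dihydroxy-2H-chromen-2-one (5,7-dihydroxycoumarin) | O=c1ccc2c(O)cc(O)cc2o1 | starting material
6 | 5-hydroxy-7-methoxy-2H-chromen-2-one | COc1cc(O)c2ccc(=O)oc2c1 | intermediate
7 | (4R)-5-hydroxy-7-methoxy-4-phenyl-3,4-dihydro-2H-chromen-2-one | COc1cc(O)c2c(c1)OC(=O)C[C@@H]2c1ccccc1 | intermediate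
8 | (4R)-5-hydroxy-7-methoxy-6-[(2E)-2-methylbut-2-enoyl]-4-phenyl-3,4-dihydro-2H-chromen-2-one | C/C=C(\C)C(=O)c1c(O)c2c(cc1OC)OC(=O)C[C@@H]2c1ccccc1 | intermediate
9 | δ-lactone (onto O7) of (3R)-3-[(2R,3S)-7-hydroxy-5-methoxy-2,3-dimethyl-4-oxo-3,4-dihydro-2H-chromen-8-yl]-3-phenylpropanoic acid (cis-chromanone) | O=C1[C@@H](C)[C@@H](C)Oc2c1c(OC)cc3OC(=O)C[C@H](c4ccccc4)c23 | intermediate
10 | δ-lactone (onto O7) of (3R)-3-[(2R,3R)-5,7-dihydroxy-2,3-dimethyl-4-oxo-3,4-dihydro-2H-chromen-8-yl]-3-phenylpropanoic acid (trans-chromanone) | O=C1[C@H](C)[C@@H](C)Oc2c1c(O)cc3OC(=O)C[C@H](c4ccccc4)c23 | intermediate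
11 | methyl (3R)-3-[(2R,3R)-5,7-dihydroxy-2,3-dimethyl-4-oxo-3,4-dihydro-2H-chromen-8-yl]-3-phenylpropanoate (formed in the flask in step 9) | O=C1[C@H](C)[C@@H](C)Oc2c1c(O)cc(O)c2[C@H](CC(=O)OC)c1ccccc1 | intermediate
12 | methyl (3R)-3-[(2R,3R)-5,7-dihydroxy-2,3-dimethyl-6-(3-methylbut-2-en-1-yl)-4-oxo-3,4-dihydro-2H-chromen-8-yl]-3-phenylpropanoate | O=C1[C@H](C)[C@@H](C)Oc2c1c(O)c(CC=C(C)C)c(O)c2[C@H](CC(=O)OC)c1ccccc1 | intermediate
13 | methyl (3R)-3-{(2R,3R)-6-(2-formyl-5-methylhex-5-en-1-yl)-4-hydroxy-2,3-dimethyl-6-(3-methylbut-2-en-1-yl)-5,7-dioxo-2,3,6,7-tetrahydro-5H-chromen-8-yl}-3-phenylpropanoate; C6 arranged as in 17, both epimers at the formyl-bearing carbon (formed in the flask in step 10) | C=C(C)CCC(C=O)C[C@@]1(CC=C(C)C)C(=O)C2=C(O)[C@H](C)[C@@H](C)OC2=C([C@H](CC(=O)OC)c2ccccc2)C1=O | intermediate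
14 | ring-D lactol of 13: O5 of the C5 enol bonded to C3''H(OH), giving the ring O5–C5(=C4a)–C6–C1''H2–C2''H(CH2CH2C(CH3)=CH2)–C3''H(OH); C4=O, C7=O, C8=C8a; C6 (S), C2'' (R), C2 (R), C3 (R), C1' (R), anomer mixture at C3'' | C=C(C)CC[C@@H]1C[C@]2(CC=C(C)C)C(=O)C([C@H](CC(=O)OC)c3ccccc3)=C3O[C@H](C)[C@@H](C)C(=O)C3=C2OC1O | intermediate
15 | open-chain (2''R)-aldehyde, the single epimer of 13 (C6 arranged as in 17; its CIP label here is R because the formyl-bearing chain outranks prenyl) (formed in the flask in step 11) | C=C(C)CC[C@@H](C=O)C[C@@]1(CC=C(C)C)C(=O)C2=C(O)[C@H](C)[C@@H](C)OC2=C([C@H](CC(=O)OC)c2ccccc2)C1=O | intermediate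
16 | methyl (3R)-3-{(2R,3R,6S)-4-hydroxy-2,3-dimethyl-6-(3-methylbut-2-en-1-yl)-6-[(2R)-5-methyl-2-(2-methylprop-1-en-1-yl)hex-5-en-1-yl]-5,7-dioxo-2,3,6,7-tetrahydro-5H-chromen-8-yl}-3-phenylpropanoate | C=C(C)CC[C@@H](C=C(C)C)C[C@@]1(CC=C(C)C)C(=O)C2=C(O)[C@H](C)[C@@H](C)OC2=C([C@H](CC(=O)OC)c2ccccc2)C1=O | intermediate
17 | (3R)-3-{(2R,3R,6S)-4-hydroxy-2,3-dimethyl-6-(3-methylbut-2-en-1-yl)-6-[(2R)-5-methyl-2-(2-methylprop-1-en-1-yl)hex-5-en-1-yl]-5,7-dioxo-2,3,6,7-tetrahydro-5H-chromen-8-yl}-3-phenylpropanoic acid (CNP0155375.5) | C=C(C)CC[C@@H](C=C(C)C)C[C@@]1(CC=C(C)C)C(=O)C2=C(O)[C@H](C)[C@@H](C)OC2=C([C@H](CC(=O)O)c2ccccc2)C1=O | target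

**Step count**
Total: 12 steps. Longest linear sequence: 9 steps (steps 4–12, from 5); steps 1–3 form the side branch that joins in step 10.

**Three steps most likely to fail**

Step 10. The ion pair may discriminate poorly between the two faces of C6, the amine-mediated equilibration may erode the C6 configuration by retro-Michael cleavage, or ring D may close incompletely so that the relay to C2'' is weak. The fallback replaces catalyst control by relay, separation and recycling. It sets out from 12 and 4: the addition is run with an achiral base (Et3N, MeOH, 0 °C) and followed by the same pyrrolidine/AcOH equilibration. Because the relay couples C2'' to C6, only two diastereomers should form, lactol 14 and its (6R,2''S) diastereomer F1, which differ in their relation to C2, C3 and C1' and are separated by chromatography. F1 should revert to 12 and 4 by retro-Michael cleavage on warming with CsOH·H2O in THF and is resubmitted. The route is rejoined at 14.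

Step 9. O-alkylation at O7 and a second prenylation at C6 with dearomatisation may compete with mono-C-prenylation. The fallback uses sigmatropic delivery instead of direct C-alkylation. It sets out from 10: methanolysis (NaOMe, MeOH) with neutral work-up gives isolated 11. O7 (5-OH is chelated and inert) is alkylated with methyl 2-methylbut-3-yn-2-yl carbonate (DBU, CuCl2 cat., MeCN, 0 °C) to methyl (3R)-3-{(2R,3R)-5-hydroxy-2,3-dimethyl-7-[(2-methylbut-3-yn-2-yl)oxy]-4-oxo-3,4-dihydro-2H-chromen-8-yl}-3-phenylpropanoate F2. Semi-hydrogenation (H2, Pd/CaCO3 poisoned with Pb(OAc)2, quinoline, EtOAc) gives the corresponding 7-[(2-methylbut-3-en-2-yl)oxy] ether F3. Aromatic Claisen rearrangement (N,N-diethylaniline, 130 °C) can go only to C6, the single free ortho position, and delivers the prenyl group with allylic inversion; any relactonised material is reopened with NaOMe/MeOH. The route is rejoined at 12.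

Step 6. Acylation may occur at C8 instead of C6, the Lewis acid may close the enone to racemic chromanone before the asymmetric step, or HCl may add to the enone. The fallback uses a one-carbon homologation instead of Friedel–Crafts acylation. It sets out from 7: ortho-specific formylation (MgCl2, Et3N, (CH2O)n, MeCN, 80 °C) gives (4R)-5-hydroxy-7-methoxy-2-oxo-4-phenyl-3,4-dihydro-2H-chromene-6-carbaldehyde F4. Nozaki–Hiyama–Kishi addition of (E)-2-bromobut-2-ene (CrCl2, NiCl2 cat., DMF, 23 °C) gives (4R)-5-hydroxy-6-[(2E)-1-hydroxy-2-methylbut-2-en-1-yl]-7-methoxy-4-phenyl-3,4-dihydro-2H-chromen-2-one F5 as a carbinol epimer mixture. MnO2 oxidation (CH2Cl2, 23 °C) gives the tigloyl ketone under neutral conditions. The route is rejoined at 8.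

**Further compounds**
F1 | step 10 | (6R,2''S) diastereomer of lactol 14 (C2, C3 and C1' as in 14; anomer mixture) | C=C(C)CC[C@H]1C[C@@]2(CC=C(C)C)C(=O)C([C@H](CC(=O)OC)c3ccccc3)=C3O[C@H](C)[C@@H](C)C(=O)C3=C2OC1O
F2 | step 9 | methyl (3R)-3-{(2R,3R)-5-hydroxy-2,3-dimethyl-7-[(2-methylbut-3-yn-2-yl)oxy]-4-oxo-3,4-dihydro-2H-chromen-8-yl}-3-phenylpropanoate | O=C1[C@H](C)[C@@H](C)Oc2c1c(O)cc(OC(C)(C)C#C)c2[C@H](CC(=O)OC)c1ccccc1
F3 | step 9 | methyl (3R)-3-{(2R,3R)-5-hydroxy-2,3-dimethyl-7-[(2-methylbut-3-en-2-yl)oxy]-4-oxo-3,4-dihydro-2H-chromen-8-yl}-3-phenylpropanoate | O=C1[C@H](C)[C@@H](C)Oc2c1c(O)cc(OC(C)(C)C=C)c2[C@H](CC(=O)OC)c1ccccc1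
F4 | step 6 | (4R)-5-hydroxy-7-methoxy-2-oxo-4-phenyl-3,4-dihydro-2H-chromene-6-carbaldehyde | COc1cc2OC(=O)C[C@H](c3ccccc3)c2c(O)c1C=O
F5 | step 6 | (4R)-5-hydroxy-6-[(2E)-1-hydroxy-2-methylbut-2-en-1-yl]-7-methoxy-4-phenyl-3,4-dihydro-2H-chromen-2-one (carbinol epimers) | COc1cc2OC(=O)C[C@H](c3ccccc3)c2c(O)c1C(O)/C(C)=C/C
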